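**Plan**

- The ring of the target is a 2,5-dimethoxy-1,4-benzoquinone made of two MeO–C=C(indolyl)–C=O units joined head to tail. Each ring C–OMe is an enol-ether carbon that can carry lithium (an acyl-anion equivalent), and each ring C=O is an ester carbon already at the quinone oxidation level.
- Retrosynthesis: remove the two N-silyl groups, then cut both ring C(=O)–C(OMe) bonds to give a tert-butyl and a methyl (E)-3-methoxy-2-(indol-3-yl)acrylate. Each acrylate goes back to an indol-3-ylacetate (C=CH–OMe from methyl formate and dimethyl sulfate); the 7-prenyl group comes from a C7–Br, and the acetate arm from a diazoacetate.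
- Forward: the two N-silyl indol-3-ylacetates are made and converted into the (E)-β-methoxyacrylates. The quinone ring, the only ring made, forms in one flask by a [3+3] double acylation, and the N–Si bonds are cleaved last.
- Stereochemistry: the target has no stereocentre. The only element that matters is the E geometry of both acrylates (vinyl H cis to the acyl group), which comes from the O-methylation of the formyl-ester enolates and becomes the cis ring geometry.

Key step: step 7

Remark: the silyl triflates, the amide bases (as solutions), 6 and 8 are taken as purchased; TIPS is used on the unhindered indole and the smaller TBS on the indole whose N1 is flanked by the C7 substituent.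

**Route**

Step 1
Reactants: 1 methyl 2-(1H-indol-3-yl)acetate
Product: 2 methyl 2-[1-(triisopropylsilyl)-1H-indol-3-yl]acetate
Conditions: NaN(SiMe3)2, THF, −78 °C; TIPSOTf, −78 → 0 °C
Reagents that add atoms: triisopropylsilyl trifluoromethanesulfonate (TIPSOTf), CC(C)[Si](OS(=O)(=O)C(F)(F)F)(C(C)C)C(C)C
Why: N-silylation of the indolyl anion (N–H is deprotonated before the ester CH2), giving a bulky N-substituent that has no directing heteroatom and shields indole C2 from later lithiation.

Step 2
Reactants: 2 methyl 2-[1-(triisopropylsilyl)-1H-indol-3-yl]acetate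
Product: 4 methyl (E)-3-methoxy-2-[1-(triisopropylsilyl)-1H-indol-3-yl]prop-2-enoate, via potassium enolate 3 (not isolated)
Conditions: KN(SiMe3)2, THF, −78 °C; HCO2Me, −78 → 0 °C; then DMF, Me2SO4, 0 °C → rt
Reagents that add atoms: methyl formate, COC=O; dimethyl sulfate, COS(=O)(=O)OC
Why: crossed Claisen formylation of the ester enolate followed by O-methylation of the non-chelated potassium enolate in DMF, which should give mainly the more stable E enol ether, as in the standard preparation of 2-aryl-3-methoxyacrylates.

Step 3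
Reactants: 5 7-bromo-1H-indole; 6 tert-butyl diazoacetate
Product: 7 tert-butyl 2-(7-bromo-1H-indol-3-yl)acetate
Conditions: Cu(OTf)2 (5 mol %), CH2Cl2, rt, slow addition of 6 to excess 5
Reagents that add atoms: none
Why: copper-carbenoid C3–H alkylation of a free indole (electrophilic attack at C3, then proton transfer), run before the prenyl alkene is present so that cyclopropanation cannot compete.

Step 4
Reactants: 7 tert-butyl 2-(7-bromo-1H-indol-3-yl)acetate; 8 tributyl(3-methylbut-2-en-1-yl)stannane
Product: 9 tert-butyl 2-[7-(3-methylbut-2-en-1-yl)-1H-indol-3-yl]acetate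
Conditions: Pd(PPh3)4 (5 mol %), DMF, 100 °C
Reagents that add atoms: none
Why: Stille coupling of the aryl bromide with the allylic stannane, in which C–C reductive elimination at the unsubstituted allyl terminus should give the linear 3-methylbut-2-enyl arene; the free N–H and the tert-butyl ester are inert.

Step 5
Reactants: 9 tert-butyl 2-[7-(3-methylbut-2-en-1-yl)-1H-indol-3-yl]acetate
Product: 10 tert-butyl 2-[1-(tert-butyldimethylsilyl)-7-(3-methylbut-2-en-1-yl)-1H-indol-3-yl]acetate
Conditions: NaN(SiMe3)2, THF, −78 °C; TBSOTf, −78 → 0 °C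
Reagents that add atoms: tert-butyldimethylsilyl trifluoromethanesulfonate (TBSOTf), CC(C)(C)[Si](C)(C)OS(=O)(=O)C(F)(F)F
Why: N-silylation of the indolyl anion with the reactive silyl triflate, needed because N1 is hindered by the C7 side chain.

Step 6
Reactants: 10 tert-butyl 2-[1-(tert-butyldimethylsilyl)-7-(3-methylbut-2-en-1-yl)-1H-indol-3-yl]acetate
Product: 12 tert-butyl (E)-2-[1-(tert-butyldimethylsilyl)-7-(3-methylbut-2-en-1-yl)-1H-indol-3-yl]-3-methoxyprop-2-enoate, via potassium enolate 11 (not isolated)
Conditions: KN(SiMe3)2, THF, −78 °C; HCO2Me, −78 → 0 °C; then DMF, Me2SO4, 0 °C → rt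
Reagents that add atoms: methyl formate, COC=O; dimethyl sulfate, COS(=O)(=O)OC
Why: the same crossed Claisen formylation and O-methylation as in step 2; the methoxide set free is consumed at once by the acidic formyl ester, so the N–Si bond and the tert-butyl ester should survive.

Step 7
Reactants: 12 tert-butyl (E)-2-[1-(tert-butyldimethylsilyl)-7-(3-methylbut-2-en-1-yl)-1H-indol-3-yl]-3-methoxyprop-2-enoate; 4 methyl (E)-3-methoxy-2-[1-(triisopropylsilyl)-1H-indol-3-yl]prop-2-enoate
Product: 16 3-[1-(tert-butyldimethylsilyl)-7-(3-methylbut-2-en-1-yl)-1H-indol-3-yl]-2,5-dimethoxy-6-[1-(triisopropylsilyl)-1H-indol-3-yl]cyclohexa-2,5-diene-1,4-dione, via vinyllithium 13 (not isolated), via divinyl ketone 14 (not isolated), via lithiated ketone 15 (not isolated)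
Conditions: 12, LiTMP (1.05 equiv), THF, −95 °C; 4 (0.95 equiv), −95 → −78 °C; LiTMP (1.2 equiv), −78 → −40 °C; AcOH
Reagents that add atoms: none
Why: Proposed new method: LiTMP removes from 12 the vinyl H that lies cis to the ester and alpha to the methoxy oxygen, giving the ester-chelated α-methoxyvinyllithium 13 (an acyl-anion equivalent), which adds to the methyl ester C=O of unlithiated 4 and expels methoxide to give the cross-conjugated ketone 14; the second charge of LiTMP removes the one remaining vinyl H of 14 (cis to the new ketone) and vinyllithium 15 attacks the tert-butyl ester C=O with loss of tert-butoxide, which delivers the quinone at its final oxidation level. The closest known reaction types are the β-lithiation of β-alkoxyacrylates by lithium amides near −90 °C with trapping by carbonyl electrophiles (as used for tetronates) and the Parham-type cyclisation of an organolithium onto an ester; the double head-to-tail use to build a quinone is the new part. The six-membered quinone ring is closed by a 6-exo-trig addition–elimination of the vinyl carbanion at the ester carbonyl, and it can close only because the E geometry of both acrylates already holds each reacting carbon cis to the acyl group on its own double bond. No stereocentre is formed. The step needs cross- over homo-coupling and 1,2- over conjugate attack: the first is secured because a carbanion exists only on 12 when the partners meet and the tert-butyl ester of 13 resists intermolecular attack at −95 °C whereas the methyl ester of 4 does not, the second by the hard chelated vinyllithium in THF and by the donor OMe that deactivates the β-carbon of 4. The N-silyl groups neither acidify nor direct, so indole C2–H is left alone by the amide base, and the alkene carbons that bear the indoles carry no H, so neither partner nor 14 can enolise.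

Step 8
Reactants: 16 3-[1-(tert-butyldimethylsilyl)-7-(3-methylbut-2-en-1-yl)-1H-indol-3-yl]-2,5-dimethoxy-6-[1-(triisopropylsilyl)-1H-indol-3-yl]cyclohexa-2,5-diene-1,4-dione
Product: 17 3-(1H-indol-3-yl)-2,5-dimethoxy-6-[7-(3-methylbut-2-en-1-yl)-1H-indol-3-yl]cyclohexa-2,5-diene-1,4-dione
Conditions: Bu4NF (2.5 equiv), AcOH (2.5 equiv), THF, 0 °C
Reagents that add atoms: none
Why: fluoride-induced N-desilylation (the indolide is a good leaving group from silicon), buffered with acetic acid so that the vinylogous methyl esters of the quinone and the prenyl group should not be touched.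

**Compound list**

1 | methyl 2-(1H-indol-3-yl)acetate | COC(=O)Cc1c[nH]c2ccccc12 | starting material
2 | methyl 2-[1-(triisopropylsilyl)-1H-indol-3-yl]acetate | COC(=O)Cc1cn([Si](C(C)C)(C(C)C)C(C)C)c2ccccc12 | intermediate
3 | potassium 3-methoxy-3-oxo-2-[1-(triisopropylsilyl)-1H-indol-3-yl]prop-1-en-1-olate (delocalised anion, geometry not fixed; not isolated) | [K+].[O-]C=C(C(=O)OC)c1cn([Si](C(C)C)(C(C)C)C(C)C)c2ccccc12 | intermediate
4 | methyl (E)-3-methoxy-2-[1-(triisopropylsilyl)-1H-indol-3-yl]prop-2-enoate | CO/C=C(/C(=O)OC)c1cn([Si](C(C)C)(C(C)C)C(C)C)c2ccccc12 | intermediate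
5 | 7-bromo-1H-indole | Brc1cccc2cc[nH]c12 | starting material
6 | tert-butyl diazoacetate | CC(C)(C)OC(=O)C=[N+]=[N-] | starting material
7 | tert-butyl 2-(7-bromo-1H-indol-3-yl)acetate | CC(C)(C)OC(=O)Cc1c[nH]c2c(Br)cccc12 | intermediate
8 | tributyl(3-methylbut-2-en-1-yl)stannane | CCCC[Sn](CCCC)(CCCC)CC=C(C)C | starting material
9 | tert-butyl 2-[7-(3-methylbut-2-en-1-yl)-1H-indol-3-yl]acetate | CC(C)=CCc1cccc2c(CC(=O)OC(C)(C)C)c[nH]c12 | intermediate
10 | tert-butyl 2-[1-(tert-butyldimethylsilyl)-7-(3-methylbut-2-en-1-yl)-1H-indol-3-yl]acetate | CC(C)=CCc1cccc2c(CC(=O)OC(C)(C)C)cn([Si](C)(C)C(C)(C)C)c12 | intermediate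
11 | potassium 3-(tert-butoxy)-3-oxo-2-[1-(tert-butyldimethylsilyl)-7-(3-methylbut-2-en-1-yl)-1H-indol-3-yl]prop-1-en-1-olate (delocalised anion, geometry not fixed; not isolated) | [K+].[O-]C=C(C(=O)OC(C)(C)C)c1cn([Si](C)(C)C(C)(C)C)c2c(CC=C(C)C)cccc12 | intermediate
12 | tert-butyl (E)-2-[1-(tert-butyldimethylsilyl)-7-(3-methylbut-2-en-1-yl)-1H-indol-3-yl]-3-methoxyprop-2-enoate | CO/C=C(/C(=O)OC(C)(C)C)c1cn([Si](C)(C)C(C)(C)C)c2c(CC=C(C)C)cccc12 | intermediate
13 | tert-butyl (E)-2-[1-(tert-butyldimethylsilyl)-7-(3-methylbut-2-en-1-yl)-1H-indol-3-yl]-3-lithio-3-methoxyprop-2-enoate (Li cis to the ester; not isolated) | CO/C([Li])=C(/C(=O)OC(C)(C)C)c1cn([Si](C)(C)C(C)(C)C)c2c(CC=C(C)C)cccc12 | intermediate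
14 | tert-butyl (2E,5E)-2-[1-(tert-butyldimethylsilyl)-7-(3-methylbut-2-en-1-yl)-1H-indol-3-yl]-3,6-dimethoxy-4-oxo-5-[1-(triisopropylsilyl)-1H-indol-3-yl]hexa-2,5-dienoate (ketone cis to the ester, vinyl H cis to the ketone; not isolated) | CO/C=C(/C(=O)/C(OC)=C(\C(=O)OC(C)(C)C)c1cn([Si](C)(C)C(C)(C)C)c2c(CC=C(C)C)cccc12)c1cn([Si](C(C)C)(C(C)C)C(C)C)c2ccccc12 | intermediate
15 | tert-butyl (2E,5E)-2-[1-(tert-butyldimethylsilyl)-7-(3-methylbut-2-en-1-yl)-1H-indol-3-yl]-6-lithio-3,6-dimethoxy-4-oxo-5-[1-(triisopropylsilyl)-1H-indol-3-yl]hexa-2,5-dienoate (not isolated) | CO/C([Li])=C(/C(=O)/C(OC)=C(\C(=O)OC(C)(C)C)c1cn([Si](C)(C)C(C)(C)C)c2c(CC=C(C)C)cccc12)c1cn([Si](C(C)C)(C(C)C)C(C)C)c2ccccc12 | intermediate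
16 | 3-[1-(tert-butyldimethylsilyl)-7-(3-methylbut-2-en-1-yl)-1H-indol-3-yl]-2,5-dimethoxy-6-[1-(triisopropylsilyl)-1H-indol-3-yl]cyclohexa-2,5-diene-1,4-dione | COC1=C(c2cn([Si](C(C)C)(C(C)C)C(C)C)c3ccccc23)C(=O)C(OC)=C(c2cn([Si](C)(C)C(C)(C)C)c3c(CC=C(C)C)cccc23)C1=O | intermediate
17 | 3-(1H-indol-3-yl)-2,5-dimethoxy-6-[7-(3-methylbut-2-en-1-yl)-1H-indol-3-yl]cyclohexa-2,5-diene-1,4-dione | COC1=C(c2c[nH]c3ccccc23)C(=O)C(OC)=C(c2c[nH]c3c(CC=C(C)C)cccc23)C1=O | target

**Step count and risks**

Total steps: 8. Longest linear sequence: 6 (steps 3, 4, 5, 6, 7, 8).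

Step 7 (the proposed new method). What may go wrong: proton transfer from 4 to the vinyllithium and then homo-coupling, conjugate addition–elimination at the β-carbon of 4 in place of attack at the ester, or α-elimination of lithium methoxide from a vinyllithium on warming. The fallback builds no ring and instead attaches the indoles to a ready-made quinone by known acid-promoted conjugate additions; it sets out from 5 and returns at 17. Stille coupling of 5 with 8 (Pd(PPh3)4, DMF, 100 °C) should give 7-(3-methylbut-2-en-1-yl)-1H-indole F1. Commercial indole adds through C3 to commercial 2,5-dichloro-1,4-benzoquinone (AcOH, rt), and reoxidation of the hydroquinone (DDQ) should give 2,5-dichloro-3-(1H-indol-3-yl)cyclohexa-2,5-diene-1,4-dione F2. F1 adds in the same way to the remaining ring C–H of F2, and reoxidation with Ag2CO3 on Celite should give 2,5-dichloro-3-(1H-indol-3-yl)-6-[7-(3-methylbut-2-en-1-yl)-1H-indol-3-yl]cyclohexa-2,5-diene-1,4-dione F3. NaOMe in MeOH at 0 °C then replaces both vinylogous acid chlorides by addition–elimination and should give 17.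

Step 4. What may go wrong: transfer of the allyl unit through its substituted terminus (allylic transposition to the 1,1-dimethylallyl arene) and protodestannylation. The fallback separates C–C coupling from the trisubstituted alkene; it sets out from 7 and returns at 9. Stille coupling of 7 with allyltributylstannane (Pd(PPh3)4, DMF, 100 °C), where transposition changes nothing, should give tert-butyl 2-[7-(prop-2-en-1-yl)-1H-indol-3-yl]acetate F4. Cross-metathesis of F4 with excess 2-methylbut-2-ene (second-generation Grubbs catalyst, CH2Cl2, 40 °C) should give 9.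

Step 6 (the same applies to step 2). What may go wrong: O-methylation with the methoxy group cis to the ester, C-methylation of the enolate, or loss of the N-silyl group to methoxide followed by N-methylation. The fallback sets the geometry by elimination instead of by alkylation; it sets out from 10 and returns at 12. Formylation as before (KN(SiMe3)2, HCO2Me) with an aqueous NH4Cl quench should give the hydrogen-bonded enol tert-butyl (Z)-2-[1-(tert-butyldimethylsilyl)-7-(3-methylbut-2-en-1-yl)-1H-indol-3-yl]-3-hydroxyprop-2-enoate F5. Anhydrous acetalisation (HC(OMe)3, catalytic pyridinium p-toluenesulfonate, CH2Cl2) should give racemic tert-butyl 2-[1-(tert-butyldimethylsilyl)-7-(3-methylbut-2-en-1-yl)-1H-indol-3-yl]-3,3-dimethoxypropanoate F6. KOtBu in THF at 0 °C then eliminates methanol by an E1cB path and should give the E enol ether 12.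

**Further compounds**

F1 | step 7 | 7-(3-methylbut-2-en-1-yl)-1H-indole | CC(C)=CCc1cccc2cc[nH]c12
F2 | step 7 | 2,5-dichloro-3-(1H-indol-3-yl)cyclohexa-2,5-diene-1,4-dione | O=C1C(Cl)=C(c2c[nH]c3ccccc23)C(=O)C(Cl)=C1
F3 | step 7 | 2,5-dichloro-3-(1H-indol-3-yl)-6-[7-(3-methylbut-2-en-1-yl)-1H-indol-3-yl]cyclohexa-2,5-diene-1,4-dione | O=C1C(Cl)=C(c2c[nH]c3ccccc23)C(=O)C(Cl)=C1c1c[nH]c2c(CC=C(C)C)cccc12
F4 | step 4 | tert-butyl 2-[7-(prop-2-en-1-yl)-1H-indol-3-yl]acetate | C=CCc1cccc2c(CC(=O)OC(C)(C)C)c[nH]c12
F5 | step 6 | tert-butyl (Z)-2-[1-(tert-butyldimethylsilyl)-7-(3-methylbut-2-en-1-yl)-1H-indol-3-yl]-3-hydroxyprop-2-enoate | O/C=C(\C(=O)OC(C)(C)C)c1cn([Si](C)(C)C(C)(C)C)c2c(CC=C(C)C)cccc12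
F6 | step 6 | tert-butyl 2-[1-(tert-butyldimethylsilyl)-7-(3-methylbut-2-en-1-yl)-1H-indol-3-yl]-3,3-dimethoxypropanoate (racemic) | COC(OC)C(C(=O)OC(C)(C)C)c1cn([Si](C)(C)C(C)(C)C)c2c(CC=C(C)C)cccc12
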